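**Plan**

- Retrosynthesis: the two aryl silyl ethers come off last. Ring C is cut at C2–C3 by reversing a 1,2-shift, which turns its acyloin (C3–OH next to the C4 ketone) into a tertiary α-hydroxy aldehyde on a 2-aryl-2,3-dihydrobenzofuran.
- That five-membered ring is cut at O1–C2 (phenol onto a benzylic epoxide carbon). The epoxide goes back to a (Z)-2,3-diarylallyl alcohol, and its C=C bond to an arylacetonitrile and a benzaldehyde.
- Forward: ring A is made as nitrile 5 and ring B as aldehyde 7. They are joined at the C=C bond (step 5), the alkene is epoxidised, the five-membered O-ring is closed (step 8), CH2OH is oxidised, and the ring is enlarged to ring C (step 11).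
- Stereochemistry: the Sharpless epoxidation fixes both epoxide carbons. SN2 opening by the phenoxide inverts the benzylic one and gives C2 (R). C3 is created in the ring enlargement, trans to the aryl group, by a chelated suprafacial shift.
- Feature used: C3 (CHOH) and C4 (C=O) of ring C are an acyloin whose carbonyl carbon C4 is bonded to the aryl carbon C4a and whose carbinol carbon C3 is bonded to C2. The pair can therefore arise from a carbinol/formyl pair with C2 on the carbinol carbon.

Key step: step 11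

Remark on the chemistry: the formyl group of the dihydrobenzofuran is placed cis to the 2-aryl group (hydroxyl trans), because a chelated shift from this isomer should give the 2,3-trans flavanonol directly; the other C3 epimer would give 2,3-cis and need an enolisation that endangers C2.

Starting materials bought: 2,4,6-trihydroxybenzaldehyde (the formylated form of phloroglucinol), prenyl bromide, vanillin.

Abbreviations: prenyl = 3-methylbut-2-en-1-yl; allyl = prop-2-en-1-yl; TIPS = triisopropylsilyl; TBS = tert-butyldimethylsilyl; TosMIC = p-toluenesulfonylmethyl isocyanide; DET = diethyl tartrate.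

**Step 1**
Reactants: 1 2,4,6-trihydroxybenzaldehyde; 2 prenyl bromide
Product: 3 2,6-dihydroxy-4-(prenyloxy)benzaldehyde
Conditions: K2CO3 (1.0 equiv), acetone, rt
Reagents that add atoms: none
Why: Williamson etherification, in which the 4-hydroxyl (para to the formyl group and not hydrogen-bonded to it) is the most acidic and should react first with one equivalent of base and bromide.

**Step 2**
Reactants: 3 2,6-dihydroxy-4-(prenyloxy)benzaldehyde
Product: 4 2,6-bis(allyloxy)-4-(prenyloxy)benzaldehyde
Conditions: allyl bromide (2.5 equiv), K2CO3, DMF, 60 °C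
Reagents that add atoms: allyl bromide, C=CCBr
Why: Williamson etherification of both hydrogen-bonded phenols; allyl ethers survive amide base and hydride and can later be removed by zerovalent palladium at room temperature without touching the prenyl ether or an aryl silyl ether.

**Step 3**
Reactants: 4 2,6-bis(allyloxy)-4-(prenyloxy)benzaldehyde
Product: 5 [2,6-bis(allyloxy)-4-(prenyloxy)phenyl]acetonitrile
Conditions: TosMIC, KOtBu, DME, −40 → −20 °C; then MeOH, 65 °C
Reagents that add atoms: TosMIC, Cc1ccc(cc1)S(=O)(=O)C[N+]#[C-]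
Why: van Leusen reductive cyanation, in which the TosMIC anion adds to the aldehyde, the oxazoline opens and methanolysis with loss of sulfinate and formate should give the homologous nitrile in one flask.

**Step 4**
Reactants: 6 vanillin
Product: 7 3-methoxy-4-(triisopropylsilyloxy)benzaldehyde
Conditions: TIPSCl, imidazole, CH2Cl2, rt
Reagents that add atoms: triisopropylsilyl chloride, CC(C)[Si](Cl)(C(C)C)C(C)C
Why: standard silylation of a phenol; the bulky TIPS ether should tolerate amide base, hydride, the epoxidation and the phenoxide medium of step 8, and falls to fluoride at the end.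

**Step 5**
Reactants: 5 [2,6-bis(allyloxy)-4-(prenyloxy)phenyl]acetonitrile; 7 3-methoxy-4-(triisopropylsilyloxy)benzaldehyde
Product: 10 (Z)-2-[2,6-bis(allyloxy)-4-(prenyloxy)phenyl]-3-[3-methoxy-4-(triisopropylsilyloxy)phenyl]prop-2-enenitrile, via lithium aldolate 8 (not isolated), via aldol acetate 9 (not isolated)
Conditions: LiN(SiMe3)2, THF, −78 °C; 7; Ac2O, −78 → 0 °C; DBU, rt
Reagents that add atoms: none
Why: Knoevenagel-type condensation run as aldol addition of the nitrile anion, O-acetylation and E1cB elimination so that no alkoxide meets the silyl ether; the small linear cyano group should end cis to the new aryl group, so the two aryl groups are trans (Z), as usual for α-cyanostilbenes.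

**Step 6**
Reactants: 10 the (Z)-acrylonitrile
Product: 12 (Z)-2-[2,6-bis(allyloxy)-4-(prenyloxy)phenyl]-3-[3-methoxy-4-(triisopropylsilyloxy)phenyl]prop-2-en-1-ol, via Z-enal 11 (not isolated)
Conditions: i-Bu2AlH, toluene, −78 °C; aq. citric acid, 0 °C; then NaBH4, CeCl3·7H2O, MeOH/THF, −20 °C
Reagents that add atoms: water, O
Why: partial reduction of the nitrile to the aldimine, mild hydrolysis and immediate Luche 1,2-reduction of the crude enal; keeping the enal cold and unisolated should preserve the Z geometry, which is not the thermodynamic one for a 2-arylcinnamaldehyde.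

**Step 7**
Reactants: 12 the (Z)-allylic alcohol
Product: 13 [(2R,3S)-2-[2,6-bis(allyloxy)-4-(prenyloxy)phenyl]-3-[3-methoxy-4-(triisopropylsilyloxy)phenyl]oxiran-2-yl]methanol
Conditions: Ti(OiPr)4 (20 mol %), D-(−)-DET (26 mol %), t-BuOOH, 4 Å MS, CH2Cl2, −20 °C
Reagents that add atoms: tert-butyl hydroperoxide, CC(C)(C)OO
Why: Sharpless asymmetric epoxidation, which delivers oxygen only to the hydroxyl-bearing alkene (the allyl and prenyl ethers are not allylic alcohols); with D-(−)-DET the reagent-controlled face should give the (2R,3S)-epoxide, which fixes the later C3 and, after inversion, C2.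

**Step 8**
Reactants: 13 the (2R,3S)-epoxy alcohol
Product: 15 (2R,3R)-3-(hydroxymethyl)-2-[3-methoxy-4-(triisopropylsilyloxy)phenyl]-6-(prenyloxy)-2,3-dihydro-1-benzofuran-3,4-diol (aryl cis to CH2OH), via bisphenol epoxide 14 (not isolated)
Conditions: Pd(PPh3)4 (5 mol %), TolSO2Na (2.4 equiv), degassed THF/MeOH, rt then 40 °C; aq. NH4Cl
Reagents that add atoms: none
Why: Tsuji–Trost deallylation with sulfinate as allyl acceptor frees two equivalent phenoxides (the ring is symmetric), and one should open the epoxide at its benzylic carbon by 5-endo SN2 attack with inversion, the known route from 2-(oxiranyl)phenols to 2-aryl-2,3-dihydrobenzofuran-3-ols; this sets C2 as R, and the unsubstituted allyl ethers ionise far faster than the prenyl ether at this temperature.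

**Step 9**
Reactants: 15 the dihydrobenzofuran triol
Product: 16 (2R,3R)-4-(tert-butyldimethylsilyloxy)-3-(hydroxymethyl)-2-[3-methoxy-4-(triisopropylsilyloxy)phenyl]-6-(prenyloxy)-2,3-dihydro-1-benzofuran-3-ol
Conditions: TBSCl (1.05 equiv), Et3N, CH2Cl2, 0 °C
Reagents that add atoms: tert-butyldimethylsilyl chloride, CC(C)(C)[Si](C)(C)Cl
Why: chemoselective silylation of the only phenol (Et3N forms the phenoxide, whereas the neopentyl primary and the tertiary alcohol do not react with TBSCl without a nucleophilic catalyst), which removes an acidic, oxidisable and metal-binding group before steps 10 and 11.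

**Step 10**
Reactants: 16 the silylated diol
Product: 17 (2R,3S)-4-(tert-butyldimethylsilyloxy)-3-hydroxy-2-[3-methoxy-4-(triisopropylsilyloxy)phenyl]-6-(prenyloxy)-2,3-dihydro-1-benzofuran-3-carbaldehyde (formyl cis to aryl)
Conditions: SO3·pyridine, DMSO, i-Pr2NEt, CH2Cl2, 0 °C
Reagents that add atoms: none
Why: Parikh–Doering oxidation of the primary alcohol of a 1,2-diol to the α-hydroxy aldehyde; activated DMSO at 0 °C should not cleave the glycol, attack the electron-rich arenes and alkenes, or ionise the tertiary benzylic alcohol.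

**Step 11**
Reactants: 17 the 3-formyl-3-hydroxy-2-aryl-2,3-dihydrobenzofuran
Product: 18 (2R,3R)-5-(tert-butyldimethylsilyloxy)-3-hydroxy-2-[3-methoxy-4-(triisopropylsilyloxy)phenyl]-7-(prenyloxy)-2,3-dihydro-4H-chromen-4-one
Conditions: Zn(OTf)2 (30 mol %), 2,6-di-tert-butyl-4-methylpyridine, 4 Å MS, ClCH2CH2Cl, 40 °C
Reagents that add atoms: none
Why: Proposed new method: divalent zinc should bind the tertiary hydroxyl and the formyl oxygen of 17 in a five-membered chelate (O–C3–C=O syn-periplanar), so that the C3–C2 bond stands over one face of the activated formyl group and C2 shifts suprafacially from C3 to the formyl carbon while C3 becomes the C4 ketone and the hydroxyl proton passes to the new alkoxide; the closest known reaction type is the Lewis-acid-mediated α-ketol (acyloin) rearrangement of cyclic tertiary α-hydroxy aldehydes and ketones with one-carbon ring enlargement (1-acylcycloalkanols, D-homoannulation of 17-hydroxy-20-keto steroids), which has not been shown on a 2-aryl-2,3-dihydrobenzofuran. Ring C is not closed end to end but grows from the five-membered ring by this 1,2-shift of the ring carbon C2 (five to six members, new bond C2–C3). C2 migrates with retention and stays R; the new centre C3 is controlled by the chelate, because C2 can only add to the formyl face it already lies over, which leaves the former formyl oxygen pseudo-equatorial beside the ketone, and since the formyl group is cis to the 2-aryl group in 17 the aryl group is equatorial in the same half-chair, that is 2,3-trans (3R). The step needs C2 to migrate in preference to the aryl carbon C3a and without ionisation of the benzylic C2–O1 bond: C2 carries O1 and an electron-rich aryl group (high migratory aptitude), C3a is held in the plane of the five-membered ring by the O1 bridge and cannot reach a bridged phenonium geometry, and the conjugated aryl ketone is the thermodynamic sink. A weak, non-reducing, chelating Lewis acid with a hindered pyridine is chosen so that the aldehyde is not reduced (as an aluminium isopropoxide would do by Meerwein–Ponndorf–Verley transfer) and the prenyl ether, the silyl ethers and C2 see no protic acid, and the silyl group on the neighbouring phenol rules out a competing phenoxide chelate.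

**Step 12**
Reactants: 18 the bis-silylated flavanonol
Product: 19 (2R,3R)-3,5-dihydroxy-2-(4-hydroxy-3-methoxyphenyl)-7-(prenyloxy)-2,3-dihydro-4H-chromen-4-one
Conditions: Bu4NF, AcOH, THF, 0 °C
Reagents that add atoms: none
Why: fluoride cleavage of both aryl silyl ethers, buffered with acetic acid so that the phenoxides are protonated at once and the base-sensitive flavanonol is neither opened at C2 nor enolised at C3.

**Compound list**

1 | 2,4,6-trihydroxybenzaldehyde | O=Cc1c(O)cc(O)cc1O | starting material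
2 | prenyl bromide (1-bromo-3-methylbut-2-ene) | CC(C)=CCBr | starting material
3 | 2,6-dihydroxy-4-(prenyloxy)benzaldehyde | O=Cc1c(O)cc(OCC=C(C)C)cc1O | intermediate
4 | 2,6-bis(allyloxy)-4-(prenyloxy)benzaldehyde | O=Cc1c(OCC=C)cc(OCC=C(C)C)cc1OCC=C | intermediate
5 | [2,6-bis(allyloxy)-4-(prenyloxy)phenyl]acetonitrile | N#CCc1c(OCC=C)cc(OCC=C(C)C)cc1OCC=C | intermediate
6 | vanillin | COc1cc(C=O)ccc1O | starting material
7 | 3-methoxy-4-(triisopropylsilyloxy)benzaldehyde | COc1cc(C=O)ccc1O[Si](C(C)C)(C(C)C)C(C)C | intermediate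
8 | lithium aldolate of 5 and 7 (diastereomer mixture) | [Li+].[O-]C(c1ccc(O[Si](C(C)C)(C(C)C)C(C)C)c(OC)c1)C(C#N)c1c(OCC=C)cc(OCC=C(C)C)cc1OCC=C | intermediate (not isolated)
9 | aldol acetate (diastereomer mixture) | CC(=O)OC(c1ccc(O[Si](C(C)C)(C(C)C)C(C)C)c(OC)c1)C(C#N)c1c(OCC=C)cc(OCC=C(C)C)cc1OCC=C | intermediate (not isolated)
10 | (Z)-2-[2,6-bis(allyloxy)-4-(prenyloxy)phenyl]-3-[3-methoxy-4-(triisopropylsilyloxy)phenyl]prop-2-enenitrile | N#C/C(=C\c1ccc(O[Si](C(C)C)(C(C)C)C(C)C)c(OC)c1)c1c(OCC=C)cc(OCC=C(C)C)cc1OCC=C | intermediate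
11 | (Z)-2-[2,6-bis(allyloxy)-4-(prenyloxy)phenyl]-3-[3-methoxy-4-(triisopropylsilyloxy)phenyl]prop-2-enal | O=C/C(=C\c1ccc(O[Si](C(C)C)(C(C)C)C(C)C)c(OC)c1)c1c(OCC=C)cc(OCC=C(C)C)cc1OCC=C | intermediate (not isolated)
12 | (Z)-2-[2,6-bis(allyloxy)-4-(prenyloxy)phenyl]-3-[3-methoxy-4-(triisopropylsilyloxy)phenyl]prop-2-en-1-ol | OC/C(=C\c1ccc(O[Si](C(C)C)(C(C)C)C(C)C)c(OC)c1)c1c(OCC=C)cc(OCC=C(C)C)cc1OCC=C | intermediate
13 | [(2R,3S)-2-[2,6-bis(allyloxy)-4-(prenyloxy)phenyl]-3-[3-methoxy-4-(triisopropylsilyloxy)phenyl]oxiran-2-yl]methanol | COc1cc([C@@H]2O[C@@]2(CO)c3c(OCC=C)cc(OCC=C(C)C)cc3OCC=C)ccc1O[Si](C(C)C)(C(C)C)C(C)C | intermediate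
14 | [(2R,3S)-2-[2,6-dihydroxy-4-(prenyloxy)phenyl]-3-[3-methoxy-4-(triisopropylsilyloxy)phenyl]oxiran-2-yl]methanol | COc1cc([C@@H]2O[C@@]2(CO)c3c(O)cc(OCC=C(C)C)cc3O)ccc1O[Si](C(C)C)(C(C)C)C(C)C | intermediate (not isolated)
15 | (2R,3R)-3-(hydroxymethyl)-2-[3-methoxy-4-(triisopropylsilyloxy)phenyl]-6-(prenyloxy)-2,3-dihydro-1-benzofuran-3,4-diol | COc1cc([C@H]2Oc3cc(OCC=C(C)C)cc(O)c3[C@@]2(O)CO)ccc1O[Si](C(C)C)(C(C)C)C(C)C | intermediate
16 | (2R,3R)-4-(tert-butyldimethylsilyloxy)-3-(hydroxymethyl)-2-[3-methoxy-4-(triisopropylsilyloxy)phenyl]-6-(prenyloxy)-2,3-dihydro-1-benzofuran-3-ol | COc1cc([C@H]2Oc3cc(OCC=C(C)C)cc(O[Si](C)(C)C(C)(C)C)c3[C@@]2(O)CO)ccc1O[Si](C(C)C)(C(C)C)C(C)C | intermediate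
17 | (2R,3S)-4-(tert-butyldimethylsilyloxy)-3-hydroxy-2-[3-methoxy-4-(triisopropylsilyloxy)phenyl]-6-(prenyloxy)-2,3-dihydro-1-benzofuran-3-carbaldehyde | COc1cc([C@H]2Oc3cc(OCC=C(C)C)cc(O[Si](C)(C)C(C)(C)C)c3[C@@]2(O)C=O)ccc1O[Si](C(C)C)(C(C)C)C(C)C | intermediate
18 | (2R,3R)-5-(tert-butyldimethylsilyloxy)-3-hydroxy-2-[3-methoxy-4-(triisopropylsilyloxy)phenyl]-7-(prenyloxy)-2,3-dihydro-4H-chromen-4-one | COc1cc([C@H]2Oc3cc(OCC=C(C)C)cc(O[Si](C)(C)C(C)(C)C)c3C(=O)[C@@H]2O)ccc1O[Si](C(C)C)(C(C)C)C(C)C | intermediate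
19 | (2R,3R)-3,5-dihydroxy-2-(4-hydroxy-3-methoxyphenyl)-7-(prenyloxy)-2,3-dihydro-4H-chromen-4-one | COc1cc([C@H]2Oc3cc(OCC=C(C)C)cc(O)c3C(=O)[C@@H]2O)ccc1O | target

**Step count and weak points**

Total step count: 12. Longest linear sequence: 11 (steps 1–3 and 5–12).

Steps most likely to fail:

Step 11 (proposed method). The shift may not stay concerted, so that C2 ionises as a benzylic oxocarbenium ion and loses its configuration; the aryl carbon may migrate instead; or the aldehyde may not react. The fallback uses known chemistry, sets out from 4 and 7 and returns at 19. MeMgBr adds to 4 to give the racemic carbinol 1-[2,6-bis(allyloxy)-4-(prenyloxy)phenyl]ethanol F1, and MnO2 oxidises it to the acetophenone F2. Claisen–Schmidt condensation of F2 with 7 (pyrrolidine, EtOH) gives the (E)-chalcone F3. Juliá–Colonna epoxidation (poly-L-leucine, urea–H2O2, DBU) gives the (2R,3S)-epoxy ketone F4. Deallylation as in step 8 frees the 2',6'-dihydroxy epoxy ketone F5, whose phenoxide opens the epoxide at the benzylic carbon (6-endo, inversion) to the 4'-O-TIPS flavanonol F6. Fluoride as in step 12 turns F6 into 19.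

Step 7. Oxygen transfer to the hindered Z-configured allylic alcohol may be slow and poorly face-selective, and the titanium Lewis acid may open the electron-rich epoxide once it has formed. The fallback sets out from 12 and returns at 13. Hydroxyl-directed epoxidation with VO(acac)2 and t-BuOOH gives the racemic epoxy alcohol F7. Esterification with (S)-O-methylmandelic acid (DCC, DMAP) gives the ester F8 of 13 and the ester F9 of its enantiomer, which are separated by chromatography or crystallisation. i-Bu2AlH at −78 °C cleaves F8 to 13.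

Step 8. The 5-endo attack may be slow, leaving time for heterolysis of the tertiary benzylic C–O bond of the freed ortho-hydroxyaryl epoxide (ortho-quinone methide formation) or for loss of the silyl ether in the phenoxide medium. The fallback sets out from 13 and returns at 17. Parikh–Doering oxidation of 13 gives the epoxy aldehyde F10, in which the formyl group shuts off ionisation at the tertiary carbon and activates the benzylic carbon toward attack. Deallylation as in step 8 gives the bisphenol epoxy aldehyde F11, which closes to the 4-hydroxy aldehyde F12. Silylation as in step 9 gives 17, so that 15 and 16 are bypassed.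

**Further compounds**

F1 | step 11 | 1-[2,6-bis(allyloxy)-4-(prenyloxy)phenyl]ethanol (racemic) | CC(O)c1c(OCC=C)cc(OCC=C(C)C)cc1OCC=C
F2 | step 11 | 1-[2,6-bis(allyloxy)-4-(prenyloxy)phenyl]ethanone | CC(=O)c1c(OCC=C)cc(OCC=C(C)C)cc1OCC=C
F3 | step 11 | (E)-1-[2,6-bis(allyloxy)-4-(prenyloxy)phenyl]-3-[3-methoxy-4-(triisopropylsilyloxy)phenyl]prop-2-en-1-one | O=C(/C=C/c1ccc(O[Si](C(C)C)(C(C)C)C(C)C)c(OC)c1)c1c(OCC=C)cc(OCC=C(C)C)cc1OCC=C
F4 | step 11 | [2,6-bis(allyloxy)-4-(prenyloxy)phenyl][(2R,3S)-3-[3-methoxy-4-(triisopropylsilyloxy)phenyl]oxiran-2-yl]methanone | O=C([C@@H]1O[C@H]1c2ccc(O[Si](C(C)C)(C(C)C)C(C)C)c(OC)c2)c3c(OCC=C)cc(OCC=C(C)C)cc3OCC=C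
F5 | step 11 | [2,6-dihydroxy-4-(prenyloxy)phenyl][(2R,3S)-3-[3-methoxy-4-(triisopropylsilyloxy)phenyl]oxiran-2-yl]methanone | O=C([C@@H]1O[C@H]1c2ccc(O[Si](C(C)C)(C(C)C)C(C)C)c(OC)c2)c3c(O)cc(OCC=C(C)C)cc3O
F6 | step 11 | (2R,3R)-3,5-dihydroxy-2-[3-methoxy-4-(triisopropylsilyloxy)phenyl]-7-(prenyloxy)-2,3-dihydro-4H-chromen-4-one | COc1cc([C@H]2Oc3cc(OCC=C(C)C)cc(O)c3C(=O)[C@@H]2O)ccc1O[Si](C(C)C)(C(C)C)C(C)C
F7 | step 7 | racemic epoxy alcohol (13 and its enantiomer, 1:1) | COc1cc([C@@H]2O[C@@]2(CO)c3c(OCC=C)cc(OCC=C(C)C)cc3OCC=C)ccc1O[Si](C(C)C)(C(C)C)C(C)C.COc1cc([C@H]2O[C@]2(CO)c3c(OCC=C)cc(OCC=C(C)C)cc3OCC=C)ccc1O[Si](C(C)C)(C(C)C)C(C)C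
F8 | step 7 | (S)-O-methylmandelate of 13 | COc1cc([C@@H]2O[C@@]2(COC(=O)[C@@H](OC)c4ccccc4)c3c(OCC=C)cc(OCC=C(C)C)cc3OCC=C)ccc1O[Si](C(C)C)(C(C)C)C(C)C
F9 | step 7 | (S)-O-methylmandelate of the enantiomer of 13 | COc1cc([C@H]2O[C@]2(COC(=O)[C@@H](OC)c4ccccc4)c3c(OCC=C)cc(OCC=C(C)C)cc3OCC=C)ccc1O[Si](C(C)C)(C(C)C)C(C)C
F10 | step 8 | (2S,3S)-2-[2,6-bis(allyloxy)-4-(prenyloxy)phenyl]-3-[3-methoxy-4-(triisopropylsilyloxy)phenyl]oxirane-2-carbaldehyde | COc1cc([C@@H]2O[C@@]2(C=O)c3c(OCC=C)cc(OCC=C(C)C)cc3OCC=C)ccc1O[Si](C(C)C)(C(C)C)C(C)C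
F11 | step 8 | (2S,3S)-2-[2,6-dihydroxy-4-(prenyloxy)phenyl]-3-[3-methoxy-4-(triisopropylsilyloxy)phenyl]oxirane-2-carbaldehyde | COc1cc([C@@H]2O[C@@]2(C=O)c3c(O)cc(OCC=C(C)C)cc3O)ccc1O[Si](C(C)C)(C(C)C)C(C)C
F12 | step 8 | (2R,3S)-3,4-dihydroxy-2-[3-methoxy-4-(triisopropylsilyloxy)phenyl]-6-(prenyloxy)-2,3-dihydro-1-benzofuran-3-carbaldehyde | COc1cc([C@H]2Oc3cc(OCC=C(C)C)cc(O)c3[C@@]2(O)C=O)ccc1O[Si](C(C)C)(C(C)C)C(C)C
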